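**Retrosynthetic overview**

1. The strategy rests on the C3–C4 unit of ring C: C3, the only stereocentre (3R), carries ring B through C1', and C4 carries ring A through C4a. These two carbons map onto the two carbons of a vinylboronate, so C3–C1' and C4–C4a are cut together in one palladium-catalysed enantioselective conjunctive coupling of a ring B aryllithium, vinylB(pin) and a ring A triflate.
2. The C3–B bond left by the coupling is the handle for C2 (Matteson CH2 insertion, then oxidation). O1–C2 is the last skeletal bond, made by intramolecular Mitsunobu etherification.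
3. Ring A triflate 6 comes from 2,4,6-trihydroxybenzaldehyde (two MOM ethers, methyl ether, Baeyer–Villiger, triflation). Ring B bromide 11 comes from 4-bromoresorcinol (TIPS ether, propargyl ether, Claisen).
4. Ring order: rings A and B are bought as benzene rings; ring D (the dimethylpyran on ring B) closes in step 7, before the coupling; ring C closes last, in step 11.
5. The ring B phenol is carried as a TIPS ether: a bulky silyl chloride distinguishes the two hydroxyls of 4-bromoresorcinol, and the silyl ether survives the acid that frees the ring A phenols, so ring B stays masked during ring closure.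

Key step: step 8

Assumption: isoflavan numbering is used (ring C = O1, C2, C3, C4, C4a, C8a; ring A = C4a–C8a; ring B primed; ring D = the pyran fused to ring B), and the target is (3R). The (Sp,Sp) Mandyphos ligand, (Sp,Sp)-1,1'-bis[bis(4-methoxy-3,5-dimethylphenyl)phosphino]-2,2'-bis[(R)-α-(dimethylamino)benzyl]ferrocene, is assumed to give the (1R)-boronate as in simple aryl/aryl cases; if a model run shows the opposite sense, the (Rp,Rp) antipode is used.

**Route**

Step 1
Reactants: 1 2,4,6-trihydroxybenzaldehyde
Product: 2 2-hydroxy-4,6-bis(methoxymethoxy)benzaldehyde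
Conditions: MOMCl (2.1 equiv), i-Pr2NEt, CH2Cl2, 0 °C to rt
Reagents that add atoms: chloromethyl methyl ether (MOMCl), COCCl
Why: O-alkylation with an alkoxymethyl chloride under amine base should take the para hydroxyl and one ortho hydroxyl, while the second ortho hydroxyl stays hydrogen-bonded to the formyl group and is left free.

Step 2
Reactants: 2 2-hydroxy-4,6-bis(methoxymethoxy)benzaldehyde
Product: 3 2-methoxy-4,6-bis(methoxymethoxy)benzaldehyde
Conditions: MeI, K2CO3, DMF, rt
Reagents that add atoms: iodomethane, CI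
Why: Williamson methylation of the remaining chelated phenol fixes the future C5 methoxy group; MOM ethers are stable to carbonate.

Step 3
Reactants: 3 2-methoxy-4,6-bis(methoxymethoxy)benzaldehyde
Product: 5 2-methoxy-4,6-bis(methoxymethoxy)phenol, via aryl formate 4 (not isolated)
Conditions: mCPBA, NaHCO3, CH2Cl2, 0 °C to rt; Na2S2O3 wash; then K2CO3 (cat.), MeOH, rt, under argon
Reagents that add atoms: 3-chloroperoxybenzoic acid (mCPBA), OOC(=O)c1cccc(Cl)c1
Why: Baeyer–Villiger (Dakin-type) oxidation, in which the trioxygenated aryl group migrates in preference to hydrogen; NaHCO3 shields the MOM ethers from 3-chlorobenzoic acid and carbonate methanolysis frees the phenol from the formate.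

Step 4
Reactants: 5 2-methoxy-4,6-bis(methoxymethoxy)phenol
Product: 6 2-methoxy-4,6-bis(methoxymethoxy)phenyl trifluoromethanesulfonate
Conditions: Tf2O, pyridine, CH2Cl2, −78 to 0 °C
Reagents that add atoms: trifluoromethanesulfonic anhydride, O=S(=O)(OS(=O)(=O)C(F)(F)F)C(F)(F)F
Why: O-sulfonylation of a phenol with Tf2O/pyridine at low temperature tolerates MOM ethers and gives the electrophile for the coupling.

Step 5
Reactants: 7 4-bromobenzene-1,3-diol
Product: 8 2-bromo-5-(triisopropylsilyloxy)phenol
Conditions: TIPSCl (1.0 equiv), imidazole, CH2Cl2/DMF, −10 to 0 °C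
Reagents that add atoms: chlorotriisopropylsilane (TIPSCl), CC(C)[Si](Cl)(C(C)C)C(C)C
Why: Imidazole-mediated silylation is governed by sterics, so the bulky silyl chloride should take the hydroxyl para to bromine and leave the bromine-flanked hydroxyl free.

Step 6
Reactants: 8 2-bromo-5-(triisopropylsilyloxy)phenol; 9 3-chloro-3-methylbut-1-yne
Product: 10 [4-bromo-3-(2-methylbut-3-yn-2-yloxy)phenoxy]triisopropylsilane
Conditions: CuCl2·2H2O (1 mol%), DBU, MeCN, 0 °C
Reagents that add atoms: none
Why: Copper-catalysed propargylic etherification of a phenol with a tertiary propargylic chloride runs through a copper-bound propargyl/allenylidene cation equivalent and so works at 0 °C on an ortho-substituted phenol where direct SN2 cannot.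

Step 7
Reactants: 10 [4-bromo-3-(2-methylbut-3-yn-2-yloxy)phenoxy]triisopropylsilane
Product: 11 8-bromo-2,2-dimethyl-5-(triisopropylsilyloxy)-2H-chromene
Conditions: N,N-diethylaniline, 185 °C
Reagents that add atoms: none
Why: Aryl propargyl ether Claisen rearrangement to the only free ortho carbon (the other bears bromine), then 1,5-hydrogen shift and oxa-6π electrocyclisation, closes ring D with bromine next to the ring oxygen.

Step 8
Reactants: 11 8-bromo-2,2-dimethyl-5-(triisopropylsilyloxy)-2H-chromene; 12 vinylboronic acid pinacol ester; 6 2-methoxy-4,6-bis(methoxymethoxy)phenyl trifluoromethanesulfonate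
Product: 15 2-{(1R)-1-[2,2-dimethyl-5-(triisopropylsilyloxy)-2H-chromen-8-yl]-2-[2-methoxy-4,6-bis(methoxymethoxy)phenyl]ethyl}-4,4,5,5-tetramethyl-1,3,2-dioxaborolane, via chromen-8-yllithium 13 (not isolated), via lithium aryl(vinyl)borate 14 (not isolated)
Conditions: t-BuLi (2.0 equiv), Et2O, −78 °C; 12, −78 °C to rt; solvent switch to THF; 6 (1.1 equiv), Pd(OAc)2 (3 mol%), (Sp,Sp)-Mandyphos ligand (3.6 mol%), NaOTf (3 equiv), 60 °C
Reagents that add atoms: none
Why: Bromine–lithium exchange gives aryllithium 13, which adds to boron of 12 to give the four-coordinate borate 14; zerovalent palladium formed from Pd(OAc)2 and the ligand inserts into the C–O bond of triflate 6, the cationic arylpalladium binds the vinyl group of 14 and triggers an anti 1,2-shift of ring B from boron to C3 while C4 bonds to palladium, and reductive elimination then forms C4–C4a. The closest known reaction is the palladium-catalysed enantioselective conjunctive cross-coupling of aryl(vinyl)boron ate complexes with aryl triflates, here stretched to a triflate with an oxygen substituent on each ortho carbon. No ring closes in this step. The single new stereocentre C3 is set by the chiral bisphosphine, which selects the face of the vinyl group that palladium binds, and the (Sp,Sp) ligand is expected to give the (1R)-boronate. The step needs the metallate shift to outrun direct transmetalation and Heck-type paths: the triflate gives a cationic, alkene-seeking palladium, NaOTf removes the bromide left by the exchange as NaBr, the pinacol ester and the electron-rich ring B (ortho and para oxygens) favour migration, and the chromene alkene is 1,2-disubstituted next to a quaternary carbon and carries no boron. The ortho OMe and OMOM groups are small oxygen-linked substituents, so oxidative addition and reductive elimination at C4a are judged feasible at 60 °C with a raised catalyst loading.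

Step 9
Reactants: 15 2-{(1R)-1-[2,2-dimethyl-5-(triisopropylsilyloxy)-2H-chromen-8-yl]-2-[2-methoxy-4,6-bis(methoxymethoxy)phenyl]ethyl}-4,4,5,5-tetramethyl-1,3,2-dioxaborolane
Product: 17 (2R)-2-[2,2-dimethyl-5-(triisopropylsilyloxy)-2H-chromen-8-yl]-3-[2-methoxy-4,6-bis(methoxymethoxy)phenyl]propan-1-ol, via homologated primary boronate 16 (not isolated)
Conditions: BrCH2Cl (3 equiv), n-BuLi (2.5 equiv), THF, −78 °C to rt; then 2 M NaOH, 30% H2O2, 0 °C, short contact
Reagents that add atoms: bromochloromethane, ClCBr; hydrogen peroxide, OO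
Why: Matteson homologation, in which LiCH2Cl made in situ adds to boron and C3 migrates to CH2 with loss of chloride and retention of configuration; the primary boronate is then oxidised by alkaline peroxide at a carbon that is not the stereocentre, and the cold, short oxidation spares the aryl silyl ether.

Step 10
Reactants: 17 (2R)-2-[2,2-dimethyl-5-(triisopropylsilyloxy)-2H-chromen-8-yl]-3-[2-methoxy-4,6-bis(methoxymethoxy)phenyl]propan-1-ol
Product: 18 4-{(2R)-2-[2,2-dimethyl-5-(triisopropylsilyloxy)-2H-chromen-8-yl]-3-hydroxypropyl}-5-methoxybenzene-1,3-diol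
Conditions: 2 M HCl, MeOH/THF, 40 °C, monitored
Reagents that add atoms: none
Why: Acid-catalysed acetal exchange with methanol removes both MOM groups; the aryl TIPS ether and the primary alcohol are stable to dilute HCl, no leaving group is present that ring B could displace, and the mild temperature limits acid addition to the chromene alkene.

Step 11
Reactants: 18 4-{(2R)-2-[2,2-dimethyl-5-(triisopropylsilyloxy)-2H-chromen-8-yl]-3-hydroxypropyl}-5-methoxybenzene-1,3-diol
Product: 19 (3R)-3-[2,2-dimethyl-5-(triisopropylsilyloxy)-2H-chromen-8-yl]-5-methoxychroman-7-ol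
Conditions: PPh3, DIAD (slow addition), THF (0.01 M), 0 °C to rt
Reagents that add atoms: none
Why: Intramolecular Mitsunobu etherification, in which the primary alcohol is activated as an alkoxyphosphonium ion and displaced by the C8a phenol in a 6-exo-tet closure of ring C; the C7 phenol can react only intermolecularly, which dilution suppresses, and C3 is not a reacting centre.

Step 12
Reactants: 19 (3R)-3-[2,2-dimethyl-5-(triisopropylsilyloxy)-2H-chromen-8-yl]-5-methoxychroman-7-ol
Product: 20 (3R)-3-(5-hydroxy-2,2-dimethyl-2H-chromen-8-yl)-5-methoxychroman-7-ol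
Conditions: TBAF, AcOH (1:1), THF, 0 °C
Reagents that add atoms: none
Why: Fluoride cleaves the aryl silyl ether, and the acetic acid buffer keeps the two phenols protonated so that they are not left as oxidation-prone phenoxides.

**Compound list**

1 | 2,4,6-trihydroxybenzaldehyde | O=Cc1c(O)cc(O)cc1O | starting material
2 | 2-hydroxy-4,6-bis(methoxymethoxy)benzaldehyde | COCOc1cc(O)c(C=O)c(OCOC)c1 | intermediate
3 | 2-methoxy-4,6-bis(methoxymethoxy)benzaldehyde | COCOc1cc(OC)c(C=O)c(OCOC)c1 | intermediate
4 | 2-methoxy-4,6-bis(methoxymethoxy)phenyl formate (formed in the flask, not isolated) | COCOc1cc(OC)c(OC=O)c(OCOC)c1 | intermediate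
5 | 2-methoxy-4,6-bis(methoxymethoxy)phenol | COCOc1cc(OC)c(O)c(OCOC)c1 | intermediate
6 | 2-methoxy-4,6-bis(methoxymethoxy)phenyl trifluoromethanesulfonate | COCOc1cc(OC)c(OS(=O)(=O)C(F)(F)F)c(OCOC)c1 | intermediate
7 | 4-bromobenzene-1,3-diol (4-bromoresorcinol) | Oc1ccc(Br)c(O)c1 | starting material
8 | 2-bromo-5-(triisopropylsilyloxy)phenol | Oc1cc(O[Si](C(C)C)(C(C)C)C(C)C)ccc1Br | intermediate
9 | 3-chloro-3-methylbut-1-yne | C#CC(C)(C)Cl | starting material
10 | [4-bromo-3-(2-methylbut-3-yn-2-yloxy)phenoxy]triisopropylsilane | C#CC(C)(C)Oc1cc(O[Si](C(C)C)(C(C)C)C(C)C)ccc1Br | intermediate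
11 | 8-bromo-2,2-dimethyl-5-(triisopropylsilyloxy)-2H-chromene | CC1(C)C=Cc2c(O[Si](C(C)C)(C(C)C)C(C)C)ccc(Br)c2O1 | intermediate
12 | vinylboronic acid pinacol ester | C=CB1OC(C)(C)C(C)(C)O1 | starting material
13 | [2,2-dimethyl-5-(triisopropylsilyloxy)-2H-chromen-8-yl]lithium (formed in the flask, not isolated) | [Li]c1ccc(O[Si](C(C)C)(C(C)C)C(C)C)c2c1OC(C)(C)C=C2 | intermediate
14 | lithium [2,2-dimethyl-5-(triisopropylsilyloxy)-2H-chromen-8-yl](vinyl)(pinacolato)borate (formed in the flask, not isolated) | [Li+].C=C[B-]1(c2ccc(O[Si](C(C)C)(C(C)C)C(C)C)c3c2OC(C)(C)C=C3)OC(C)(C)C(C)(C)O1 | intermediate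
15 | 2-{(1R)-1-[2,2-dimethyl-5-(triisopropylsilyloxy)-2H-chromen-8-yl]-2-[2-methoxy-4,6-bis(methoxymethoxy)phenyl]ethyl}-4,4,5,5-tetramethyl-1,3,2-dioxaborolane | COCOc1cc(OC)c(C[C@H](c2ccc(O[Si](C(C)C)(C(C)C)C(C)C)c3c2OC(C)(C)C=C3)B2OC(C)(C)C(C)(C)O2)c(OCOC)c1 | intermediate
16 | 2-{(2R)-2-[2,2-dimethyl-5-(triisopropylsilyloxy)-2H-chromen-8-yl]-3-[2-methoxy-4,6-bis(methoxymethoxy)phenyl]propyl}-4,4,5,5-tetramethyl-1,3,2-dioxaborolane (formed in the flask, not isolated) | COCOc1cc(OC)c(C[C@H](c2ccc(O[Si](C(C)C)(C(C)C)C(C)C)c3c2OC(C)(C)C=C3)CB2OC(C)(C)C(C)(C)O2)c(OCOC)c1 | intermediate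
17 | (2R)-2-[2,2-dimethyl-5-(triisopropylsilyloxy)-2H-chromen-8-yl]-3-[2-methoxy-4,6-bis(methoxymethoxy)phenyl]propan-1-ol | COCOc1cc(OC)c(C[C@H](c2ccc(O[Si](C(C)C)(C(C)C)C(C)C)c3c2OC(C)(C)C=C3)CO)c(OCOC)c1 | intermediate
18 | 4-{(2R)-2-[2,2-dimethyl-5-(triisopropylsilyloxy)-2H-chromen-8-yl]-3-hydroxypropyl}-5-methoxybenzene-1,3-diol | COc1cc(O)cc(O)c1C[C@H](c1ccc(O[Si](C(C)C)(C(C)C)C(C)C)c2c1OC(C)(C)C=C2)CO | intermediate
19 | (3R)-3-[2,2-dimethyl-5-(triisopropylsilyloxy)-2H-chromen-8-yl]-5-methoxychroman-7-ol | COc1cc(O)cc2c1C[C@H](c1ccc(O[Si](C(C)C)(C(C)C)C(C)C)c3c1OC(C)(C)C=C3)CO2 | intermediate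
20 | (3R)-3-(5-hydroxy-2,2-dimethyl-2H-chromen-8-yl)-5-methoxychroman-7-ol (CNP0320659.1) | COc1cc(O)cc2c1C[C@H](c1ccc(O)c3c1OC(C)(C)C=C3)CO2 | target

**Step count**

Total step count: 12.
Longest linear sequence: 9 steps (steps 1–4 and 8–12, from 1). The ring B branch (steps 5–7) joins at step 8.

**Steps most likely to fail**

Step 8 (conjunctive coupling). Oxidative addition into the electron-rich triflate with two ortho oxygens may stall, direct Suzuki-type transfer of the vinyl or aryl group may outrun the metallate shift, or the enantiofacial control may erode with two ortho-substituted partners. The fallback sets out from bromide 11 and aldehyde 3 and returns to the route at alcohol 17, so it also bypasses step 9. Bromide 11 would be coupled with the Reformatsky reagent BrZnCH2CO2Et (Pd2(dba)3, XPhos, THF, 65 °C) to give ethyl [2,2-dimethyl-5-(triisopropylsilyloxy)-2H-chromen-8-yl]acetate F1. Saponification (LiOH, THF/H2O, 0 °C to rt) would give [2,2-dimethyl-5-(triisopropylsilyloxy)-2H-chromen-8-yl]acetic acid F2. Perkin condensation of F2 with aldehyde 3 (Ac2O, Et3N, 110 °C) should give (E)-2-[2,2-dimethyl-5-(triisopropylsilyloxy)-2H-chromen-8-yl]-3-[2-methoxy-4,6-bis(methoxymethoxy)phenyl]acrylic acid F3. Carboxylate-directed asymmetric hydrogenation (H2, [Ir(cod)(SIPHOX)][B(3,5-(CF3)2C6H3)4], where SIPHOX is a chiral spiro phosphine–oxazoline, Cs2CO3, MeOH), with the ligand antipode chosen for the (R)-acid, should leave the undirected chromene alkene alone and give (2R)-2-[2,2-dimethyl-5-(triisopropylsilyloxy)-2H-chromen-8-yl]-3-[2-methoxy-4,6-bis(methoxymethoxy)phenyl]propanoic acid F4. Reduction with LiAlH4 (THF, 0 °C) would give 17.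

Step 9 (Matteson homologation and oxidation). The short-lived carbenoid may decompose before it adds to the crowded secondary benzylic boron, so that unchanged 15 is oxidised to the secondary alcohol. The fallback sets out from boronate 15 and returns at the primary boronate 16. It builds the methylene in two separate metallate shifts from a carbenoid that can be preformed and used in excess. LiCHCl2 (from CH2Cl2 and n-BuLi, THF, −100 °C), then ZnCl2 on warming, would give 2-{(2R)-1-chloro-2-[2,2-dimethyl-5-(triisopropylsilyloxy)-2H-chromen-8-yl]-3-[2-methoxy-4,6-bis(methoxymethoxy)phenyl]propyl}-4,4,5,5-tetramethyl-1,3,2-dioxaborolane F5, as both epimers at the chlorine-bearing carbon. LiBHEt3 (THF, −78 °C to rt) would then add hydride to boron and shift it to carbon with loss of chloride, which removes that stereocentre and gives 16. Oxidation as in step 9 then follows.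

Step 11 (Mitsunobu closure of ring C). Intermolecular O-alkylation at the free C7 phenol, or participation of the electron-rich ring B at the activated C2, may compete with the 6-exo closure. The fallback sets out from alcohol 17 (before step 10) and returns at 19. It replaces the redox condensation by a phenoxide SN2 on a sulfonate. MsCl and Et3N (CH2Cl2, 0 °C) would give (2R)-2-[2,2-dimethyl-5-(triisopropylsilyloxy)-2H-chromen-8-yl]-3-[2-methoxy-4,6-bis(methoxymethoxy)phenyl]propyl methanesulfonate F6. Brief treatment with 2 M HCl in MeOH/THF at rt would give (2R)-3-(2,4-dihydroxy-6-methoxyphenyl)-2-[2,2-dimethyl-5-(triisopropylsilyloxy)-2H-chromen-8-yl]propyl methanesulfonate F7. K2CO3 in acetone at 50 °C would then close ring C through the C8a phenoxide to give 19, with ring B still silylated so that its phenoxide cannot take part.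

**Further compounds**

F1 | step 8 | ethyl [2,2-dimethyl-5-(triisopropylsilyloxy)-2H-chromen-8-yl]acetate | CCOC(=O)Cc1ccc(O[Si](C(C)C)(C(C)C)C(C)C)c2c1OC(C)(C)C=C2
F2 | step 8 | [2,2-dimethyl-5-(triisopropylsilyloxy)-2H-chromen-8-yl]acetic acid | OC(=O)Cc1ccc(O[Si](C(C)C)(C(C)C)C(C)C)c2c1OC(C)(C)C=C2
F3 | step 8 | (E)-2-[2,2-dimethyl-5-(triisopropylsilyloxy)-2H-chromen-8-yl]-3-[2-methoxy-4,6-bis(methoxymethoxy)phenyl]acrylic acid | COCOc1cc(OC)c(/C=C(/C(=O)O)c2ccc(O[Si](C(C)C)(C(C)C)C(C)C)c3c2OC(C)(C)C=C3)c(OCOC)c1
F4 | step 8 | (2R)-2-[2,2-dimethyl-5-(triisopropylsilyloxy)-2H-chromen-8-yl]-3-[2-methoxy-4,6-bis(methoxymethoxy)phenyl]propanoic acid | COCOc1cc(OC)c(C[C@H](c2ccc(O[Si](C(C)C)(C(C)C)C(C)C)c3c2OC(C)(C)C=C3)C(=O)O)c(OCOC)c1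
F5 | step 9 | 2-{(2R)-1-chloro-2-[2,2-dimethyl-5-(triisopropylsilyloxy)-2H-chromen-8-yl]-3-[2-methoxy-4,6-bis(methoxymethoxy)phenyl]propyl}-4,4,5,5-tetramethyl-1,3,2-dioxaborolane (both epimers at C1) | COCOc1cc(OC)c(C[C@H](c2ccc(O[Si](C(C)C)(C(C)C)C(C)C)c3c2OC(C)(C)C=C3)C(Cl)B2OC(C)(C)C(C)(C)O2)c(OCOC)c1
F6 | step 11 | (2R)-2-[2,2-dimethyl-5-(triisopropylsilyloxy)-2H-chromen-8-yl]-3-[2-methoxy-4,6-bis(methoxymethoxy)phenyl]propyl methanesulfonate | COCOc1cc(OC)c(C[C@H](c2ccc(O[Si](C(C)C)(C(C)C)C(C)C)c3c2OC(C)(C)C=C3)COS(C)(=O)=O)c(OCOC)c1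
F7 | step 11 | (2R)-3-(2,4-dihydroxy-6-methoxyphenyl)-2-[2,2-dimethyl-5-(triisopropylsilyloxy)-2H-chromen-8-yl]propyl methanesulfonate | COc1cc(O)cc(O)c1C[C@H](c1ccc(O[Si](C(C)C)(C(C)C)C(C)C)c2c1OC(C)(C)C=C2)COS(C)(=O)=O
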